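**Retrosynthetic overview**

1. The strategy rests on ring A (C4a, C5, C6, C7, C8, C8a) of the (2S)-flavanone: it carries three different oxygens (free 5-OH, 7-OMe, and O1 at C8a) and carbon substituents at C8 and C4a, a pattern that substitution of a phloroglucinol cannot differentiate, so ring A is built de novo.
2. Last disconnections: global desilylation, then ring C by Friedel–Crafts acylation (C4–C4a) of a 3-aryl-3-aryloxypropanoic acid whose C2 stereocentre is already in place.
3. Ring A: benzannulation of a 3-alkoxy-2-alkylcyclobutenone with methoxyacetylene forms C5–C6, C7–C8 and C4a–C5; the ketene oxygen becomes 5-OH, the alkyne methoxy 7-OMe, and the cyclobutenone alkoxy oxygen O1 already bonded to C2.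
4. Cyclobutenone: chiral alkynyl ether (alcohol, trichloroethylene, n-BuLi, Z-allylic bromide) plus dichloroketene, then zinc; the (S)-alcohol comes from asymmetric hydrogenation of the aryl β-keto ester, the Z-bromide from syn-carbocupration of a 4-silyloxybut-2-ynoate.
5. Ring order: ring B is purchased, ring A is formed in step 16, ring C in step 20.

Key step: step 16

Abbreviations: TIPS = triisopropylsilyl; TBDPS = tert-butyldiphenylsilyl; TBS = tert-butyldimethylsilyl; Tr = triphenylmethyl; Ar = 3,4-bis(triisopropylsilyloxy)phenyl.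

Remark on the chemistry: the chain alcohol is carried as a trityl ether (released by mild acid) and not as an oxidatively cleaved benzyl-type ether, because a quinone oxidant would also attack the allyl-substituted, trioxygenated ring A; the hindered catechol TIPS ethers are assumed to survive KH and n-BuLi.

**Route**

Step 1
Reactants: 1 3,4-dihydroxybenzaldehyde
Product: 2 3,4-bis(triisopropylsilyloxy)benzaldehyde
Conditions: TIPSCl, imidazole, DMF, rt
Reagents that add atoms: triisopropylsilyl chloride, CC(C)[Si](Cl)(C(C)C)C(C)C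
Why: Imidazole-promoted silylation of both phenols should give hindered aryl silyl ethers that tolerate the alkoxide, organolithium and Lewis-acid steps ahead and come off with fluoride at the end.

Step 2
Reactants: 2 3,4-bis(triisopropylsilyloxy)benzaldehyde
Product: 3 ethyl 3-Ar-3-oxopropanoate
Conditions: N2CHCO2Et, NbCl5 (5 mol%), CH2Cl2, rt
Reagents that add atoms: ethyl diazoacetate, CCOC(=O)C=[N+]=[N-]
Why: Roskamp homologation, in which Lewis-acid-promoted addition of the diazo ester to the aldehyde is followed by a 1,2-hydride shift with loss of nitrogen, should give the β-keto ester in one step.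

Step 3
Reactants: 3 ethyl 3-Ar-3-oxopropanoate
Product: 4 ethyl (S)-3-Ar-3-hydroxypropanoate
Conditions: RuCl2[(R)-BINAP] (1 mol%), H2 (50 atm), EtOH, 50 °C
Reagents that add atoms: none
Why: Noyori asymmetric hydrogenation of the chelated β-keto ester sets the only stereocentre; the (R)-ligand, which gives (R)-3-hydroxybutanoate from acetoacetate, delivers hydrogen to the same face here, and because aryl outranks CH2CO2Et this is the (S)-carbinol needed for C2.

Step 4
Reactants: 4 ethyl (S)-3-Ar-3-hydroxypropanoate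
Product: 5 (S)-1-Ar-propane-1,3-diol
Conditions: LiBH4, THF, 0 °C to rt
Reagents that add atoms: none
Why: Borohydride reduction of the hydroxyl-activated ester should give the 1,3-diol without touching the aryl silyl ethers or the stereocentre.

Step 5
Reactants: 5 (S)-1-Ar-propane-1,3-diol
Product: 6 (S)-1-Ar-3-(trityloxy)propan-1-ol
Conditions: TrCl, Et3N, DMAP (cat.), CH2Cl2, 0 °C to rt
Reagents that add atoms: trityl chloride, ClC(c1ccccc1)(c1ccccc1)c1ccccc1
Why: Tritylation is strongly selective for the primary over the secondary benzylic hydroxyl on steric grounds, and the trityl ether is inert to KH and n-BuLi.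

Step 6
Reactants: 6 (S)-1-Ar-3-(trityloxy)propan-1-ol; 7 trichloroethylene
Product: 9 (S)-1-Ar-3-(trityloxy)propyl (E)-1,2-dichlorovinyl ether, via potassium alkoxide 8 (not isolated)
Conditions: KH (1.1 equiv), THF, 0 °C to rt; then Cl2C=CHCl (1.1 equiv), −50 °C to rt
Reagents that add atoms: none
Why: Net vinylic substitution of chloride by the potassium alkoxide (elimination–addition, the trichloroethylene route to alkynyl ethers) should give the dichlorovinyl ether with the C–O bond of the stereocentre untouched.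

Step 7
Reactants: 10 propargyl alcohol
Product: 11 tert-butyl(diphenyl)(prop-2-ynyloxy)silane
Conditions: TBDPSCl, imidazole, CH2Cl2, rt
Reagents that add atoms: tert-butyldiphenylsilyl chloride, CC(C)(C)[Si](Cl)(c1ccccc1)c1ccccc1
Why: Standard silylation; the TBDPS ether is chosen because it survives the acidic detritylation of step 18.

Step 8
Reactants: 11 tert-butyl(diphenyl)(prop-2-ynyloxy)silane
Product: 13 ethyl 4-(tert-butyldiphenylsilyloxy)but-2-ynoate, via lithium acetylide 12 (not isolated)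
Conditions: n-BuLi, THF, −78 °C; then ClCO2Et, −78 °C to 0 °C
Reagents that add atoms: ethyl chloroformate, CCOC(=O)Cl
Why: Deprotonation of the terminal alkyne and C-acylation of the lithium acetylide with the chloroformate is routine.

Step 9
Reactants: 13 ethyl 4-(tert-butyldiphenylsilyloxy)but-2-ynoate
Product: 15 ethyl (Z)-4-(tert-butyldiphenylsilyloxy)-3-methylbut-2-enoate, via alkenylcuprate 14 (not isolated)
Conditions: Me2CuLi (from MeLi, CuI), THF, −78 °C; MeOH then aq. NH4Cl at −78 °C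
Reagents that add atoms: lithium dimethylcuprate, [Li+].C[Cu-]C
Why: Syn carbocupration of the ynoate and protonation of the configurationally stable alkenylcuprate at −78 °C with retention place methyl and hydrogen cis, so CH2OSi and CO2Et are cis, which is the Z geometry of the target side chain.

Step 10
Reactants: 15 ethyl (Z)-4-(tert-butyldiphenylsilyloxy)-3-methylbut-2-enoate
Product: 16 (Z)-4-(tert-butyldiphenylsilyloxy)-3-methylbut-2-en-1-ol
Conditions: i-Bu2AlH (2.2 equiv), CH2Cl2, −78 °C to 0 °C; aq. potassium sodium tartrate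
Reagents that add atoms: none
Why: 1,2-Reduction of the enoate by the aluminium hydride should give the allylic alcohol without isomerising the trisubstituted alkene.

Step 11
Reactants: 16 (Z)-4-(tert-butyldiphenylsilyloxy)-3-methylbut-2-en-1-ol
Product: 17 [(Z)-4-bromo-2-methylbut-2-enyloxy](tert-butyl)diphenylsilane
Conditions: CBr4, PPh3, CH2Cl2, 0 °C
Reagents that add atoms: carbon tetrabromide, BrC(Br)(Br)Br
Why: Appel bromination is an SN2 displacement at the primary allylic carbon under neutral conditions and should keep the Z geometry.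

Step 12
Reactants: 9 (S)-1-Ar-3-(trityloxy)propyl (E)-1,2-dichlorovinyl ether; 17 [(Z)-4-bromo-2-methylbut-2-enyloxy](tert-butyl)diphenylsilane
Product: 20 (S)-1-Ar-3-(trityloxy)propyl (Z)-6-(tert-butyldiphenylsilyloxy)-5-methylhex-4-en-1-ynyl ether, via chloroalkynyl ether 18 (not isolated), via lithium alkynyl ether 19 (not isolated)
Conditions: n-BuLi (2.1 equiv), THF, −78 to −40 °C; then 17, DMPU, −78 to 0 °C
Reagents that add atoms: none
Why: n-BuLi eliminates HCl to the chloroalkyne and then exchanges chlorine for lithium, and the lithium alkynyl ether is alkylated by SN2 at the primary allylic bromide (acetylide alkylation), the product being kept below room temperature because benzylic alkynyl ethers rearrange on heating.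

Step 13
Reactants: 20 (S)-1-Ar-3-(trityloxy)propyl (Z)-6-(tert-butyldiphenylsilyloxy)-5-methylhex-4-en-1-ynyl ether
Product: 21 4,4-dichloro-3-[(S)-1-Ar-3-(trityloxy)propoxy]-2-[(Z)-4-(tert-butyldiphenylsilyloxy)-3-methylbut-2-enyl]cyclobut-2-enone
Conditions: Cl3CCOCl (1.2 equiv), Zn–Cu couple, Et2O–DME, 0 °C to rt
Reagents that add atoms: trichloroacetyl chloride, ClC(Cl)(Cl)C(Cl)=O
Why: Ketene–alkyne [2+2] cycloaddition of dichloroketene, whose carbonyl carbon bonds to the alkyne carbon β to oxygen, should give the 3-alkoxycyclobutenone, since the ynol ether is far more nucleophilic than the trisubstituted alkene and DME ties up ZnCl2.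

Step 14
Reactants: 21 4,4-dichloro-3-[(S)-1-Ar-3-(trityloxy)propoxy]-2-[(Z)-4-(tert-butyldiphenylsilyloxy)-3-methylbut-2-enyl]cyclobut-2-enone
Product: 22 3-[(S)-1-Ar-3-(trityloxy)propoxy]-2-[(Z)-4-(tert-butyldiphenylsilyloxy)-3-methylbut-2-enyl]cyclobut-2-enone
Conditions: Zn dust, AcOH, TMEDA, EtOH–THF, 0 °C
Reagents that add atoms: none
Why: Reductive dechlorination of the α,α-dichloro ketone by zinc under amine-buffered conditions should leave the vinylogous ester, the trityl ether and the silyl ethers intact.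

Step 15
Reactants: 23 chloroacetaldehyde dimethyl acetal
Product: 25 methoxyacetylene, via sodium methoxyacetylide 24 (not isolated)
Conditions: NaNH2 (3 equiv), liq. NH3, −33 °C; cold aq. NaCl quench at −70 °C; distilled into toluene
Reagents that add atoms: none
Why: Double elimination (HCl, then methanol) by NaNH2 gives the sodium acetylide, protonated on quench; the methoxy ether has no β-hydrogen and so tolerates the heating of step 16.

Step 16
Reactants: 22 3-[(S)-1-Ar-3-(trityloxy)propoxy]-2-[(Z)-4-(tert-butyldiphenylsilyloxy)-3-methylbut-2-enyl]cyclobut-2-enone; 25 methoxyacetylene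
Product: 30 3-methoxy-5-[(S)-1-Ar-3-(trityloxy)propoxy]-4-[(Z)-4-(tert-butyldiphenylsilyloxy)-3-methylbut-2-enyl]phenol, via vinylketene 26 (not isolated), via vinylcyclobutenone 27 (not isolated), via dienylketene 28 (not isolated), via cyclohexadienone 29 (not isolated)
Conditions: 25 (2 equiv), toluene, sealed tube, 80 °C then 110 °C
Reagents that add atoms: none
Why: Heating opens cyclobutenone 22 by a 4π electrocyclic reaction to vinylketene 26, whose ketene C=C adds methoxyacetylene in a [2+2] cycloaddition (ketene carbonyl carbon to the unsubstituted alkyne carbon, forming C5–C6 and C7–C8) to give 27; a second 4π opening gives dienylketene 28, which closes ring A by a thermal disrotatory 6π electrocyclisation (C4a–C5) to 29 and tautomerises to phenol 30. This is the Danheiser benzannulation of a cyclobutenone with an alkoxyacetylene, a known reaction class for alkyl- and oxygen-substituted cyclobutenones, applied here to one whose alkoxy group is chiral. Ring A is therefore closed by 6π electrocyclisation of a dienylketene and not by substitution on an arene. No stereocentre is formed (the quaternary carbon of 27 is lost on ring opening), and the C2 centre from step 3 and the Z alkene lie outside the reacting π system under neutral thermal conditions. The step needs the correct orientation of the [2+2] addition and reaction of the ketene with the alkyne in preference to the side-chain alkene, and both follow from the strong polarisation and nucleophilicity of the ynol ether. The ketene oxygen ends as the only free hydroxyl (C5), the alkyne methoxy group at C7 and the cyclobutenone oxygen at C8a as O1, so the three ring-A oxygens need no later differentiation.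

Step 17
Reactants: 30 3-methoxy-5-[(S)-1-Ar-3-(trityloxy)propoxy]-4-[(Z)-4-(tert-butyldiphenylsilyloxy)-3-methylbut-2-enyl]phenol
Product: 31 TBS ether of phenol 30
Conditions: TBSCl, imidazole, DMF, rt
Reagents that add atoms: tert-butyldimethylsilyl chloride, CC(C)(C)[Si](C)(C)Cl
Why: Silylation of the only free phenol protects the electron-rich ring A from the oxidant of step 19 while keeping C4a activated for step 20.

Step 18
Reactants: 31 TBS ether of phenol 30
Product: 32 (S)-3-Ar-3-(aryloxy)propan-1-ol (31 without the trityl group)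
Conditions: camphorsulfonic acid (0.1 equiv), MeOH–CH2Cl2 (1:1), 0 °C to rt
Reagents that add atoms: none
Why: Acid-catalysed solvolysis of the trityl ether through the trityl cation, trapped by methanol, should proceed at an acidity that leaves the aryl silyl ethers, the TBDPS ether and the benzylic aryl ether intact.

Step 19
Reactants: 32 (S)-3-Ar-3-(aryloxy)propan-1-ol
Product: 34 (S)-3-Ar-3-(aryloxy)propanoic acid, via aldehyde 33 (not isolated)
Conditions: TEMPO (0.2 equiv), PhI(OAc)2 (2.2 equiv), MeCN–H2O, rt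
Reagents that add atoms: water, O
Why: Oxoammonium (TEMPO) oxidation takes the primary alcohol through the aldehyde hydrate to the acid under near-neutral conditions that spare the alkene, the silyl ethers and the arenes.

Step 20
Reactants: 34 (S)-3-Ar-3-(aryloxy)propanoic acid
Product: 36 (2S)-2-Ar-5-(tert-butyldimethylsilyloxy)-8-[(Z)-4-(tert-butyldiphenylsilyloxy)-3-methylbut-2-enyl]-7-methoxychroman-4-one, via mixed anhydride 35 (not isolated)
Conditions: (CF3CO)2O (1.1 equiv), CH2Cl2, −20 to 0 °C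
Reagents that add atoms: none
Why: Intramolecular Friedel–Crafts acylation through the mixed trifluoroacetic anhydride closes ring C at C4a, the only position the tether from O1 can reach, and this carbon is activated by three oxygens so that no strong Lewis acid is needed and the C2 ether should not ionise.

Step 21
Reactants: 36 protected flavanone
Product: 37 (2S)-2-(3,4-dihydroxyphenyl)-5-hydroxy-8-[(Z)-4-hydroxy-3-methylbut-2-enyl]-7-methoxychroman-4-one
Conditions: Bu4NF/AcOH (1:1, excess), THF, 0 °C to rt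
Reagents that add atoms: none
Why: Fluoride cleaves all four silyl ethers, and the acetic acid buffer keeps the medium below the basicity at which the flavanone would open to the chalcone and racemise.

**Compound list**

1 | 3,4-dihydroxybenzaldehyde | O=Cc1ccc(O)c(O)c1 | starting material
2 | 3,4-bis(triisopropylsilyloxy)benzaldehyde | O=Cc1ccc(O[Si](C(C)C)(C(C)C)C(C)C)c(O[Si](C(C)C)(C(C)C)C(C)C)c1 | intermediate
3 | ethyl 3-[3,4-bis(triisopropylsilyloxy)phenyl]-3-oxopropanoate | CCOC(=O)CC(=O)c1ccc(O[Si](C(C)C)(C(C)C)C(C)C)c(O[Si](C(C)C)(C(C)C)C(C)C)c1 | intermediate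
4 | ethyl (S)-3-[3,4-bis(triisopropylsilyloxy)phenyl]-3-hydroxypropanoate | O[C@H](c2ccc(O[Si](C(C)C)(C(C)C)C(C)C)c(O[Si](C(C)C)(C(C)C)C(C)C)c2)CC(=O)OCC | intermediate
5 | (S)-1-[3,4-bis(triisopropylsilyloxy)phenyl]propane-1,3-diol | O[C@H](c2ccc(O[Si](C(C)C)(C(C)C)C(C)C)c(O[Si](C(C)C)(C(C)C)C(C)C)c2)CCO | intermediate
6 | (S)-1-[3,4-bis(triisopropylsilyloxy)phenyl]-3-(trityloxy)propan-1-ol | O[C@H](c2ccc(O[Si](C(C)C)(C(C)C)C(C)C)c(O[Si](C(C)C)(C(C)C)C(C)C)c2)CCOC(c3ccccc3)(c3ccccc3)c3ccccc3 | intermediate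
7 | trichloroethylene | ClC=C(Cl)Cl | starting material
8 | potassium alkoxide of 6 | [K+].[O-][C@H](c2ccc(O[Si](C(C)C)(C(C)C)C(C)C)c(O[Si](C(C)C)(C(C)C)C(C)C)c2)CCOC(c3ccccc3)(c3ccccc3)c3ccccc3 | intermediate
9 | (S)-1-Ar-3-(trityloxy)propyl (E)-1,2-dichlorovinyl ether | Cl/C=C(/Cl)O[C@H](c2ccc(O[Si](C(C)C)(C(C)C)C(C)C)c(O[Si](C(C)C)(C(C)C)C(C)C)c2)CCOC(c3ccccc3)(c3ccccc3)c3ccccc3 | intermediate
10 | propargyl alcohol | C#CCO | starting material
11 | tert-butyl(diphenyl)(prop-2-ynyloxy)silane | C#CCO[Si](c1ccccc1)(c1ccccc1)C(C)(C)C | intermediate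
12 | lithium acetylide of 11 | [Li+].[C-]#CCO[Si](c1ccccc1)(c1ccccc1)C(C)(C)C | intermediate
13 | ethyl 4-(tert-butyldiphenylsilyloxy)but-2-ynoate | CCOC(=O)C#CCO[Si](c1ccccc1)(c1ccccc1)C(C)(C)C | intermediate
14 | lithium methyl(alkenyl)cuprate, syn adduct with Cu cis to the new methyl | [Li+].C[Cu-]/C(C(=O)OCC)=C(\C)CO[Si](c1ccccc1)(c1ccccc1)C(C)(C)C | intermediate
15 | ethyl (Z)-4-(tert-butyldiphenylsilyloxy)-3-methylbut-2-enoate | CCOC(=O)/C=C(/C)CO[Si](c1ccccc1)(c1ccccc1)C(C)(C)C | intermediate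
16 | (Z)-4-(tert-butyldiphenylsilyloxy)-3-methylbut-2-en-1-ol | OC/C=C(/C)CO[Si](c1ccccc1)(c1ccccc1)C(C)(C)C | intermediate
17 | [(Z)-4-bromo-2-methylbut-2-enyloxy](tert-butyl)diphenylsilane | BrC/C=C(/C)CO[Si](c1ccccc1)(c1ccccc1)C(C)(C)C | intermediate
18 | (S)-1-Ar-3-(trityloxy)propyl chloroethynyl ether | ClC#CO[C@H](c2ccc(O[Si](C(C)C)(C(C)C)C(C)C)c(O[Si](C(C)C)(C(C)C)C(C)C)c2)CCOC(c3ccccc3)(c3ccccc3)c3ccccc3 | intermediate
19 | lithium alkynyl ether (lithium acetylide of the ethynyl ether) | [Li+].[C-]#CO[C@H](c2ccc(O[Si](C(C)C)(C(C)C)C(C)C)c(O[Si](C(C)C)(C(C)C)C(C)C)c2)CCOC(c3ccccc3)(c3ccccc3)c3ccccc3 | intermediate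
20 | (S)-1-Ar-3-(trityloxy)propyl (Z)-6-(tert-butyldiphenylsilyloxy)-5-methylhex-4-en-1-ynyl ether | C(#CC/C=C(/C)CO[Si](c4ccccc4)(c4ccccc4)C(C)(C)C)O[C@H](c2ccc(O[Si](C(C)C)(C(C)C)C(C)C)c(O[Si](C(C)C)(C(C)C)C(C)C)c2)CCOC(c3ccccc3)(c3ccccc3)c3ccccc3 | intermediate
21 | 4,4-dichloro-3-[(S)-1-Ar-3-(trityloxy)propoxy]-2-[(Z)-4-(tert-butyldiphenylsilyloxy)-3-methylbut-2-enyl]cyclobut-2-enone | O=C1C(Cl)(Cl)C(O[C@H](c2ccc(O[Si](C(C)C)(C(C)C)C(C)C)c(O[Si](C(C)C)(C(C)C)C(C)C)c2)CCOC(c3ccccc3)(c3ccccc3)c3ccccc3)=C1C/C=C(/C)CO[Si](c4ccccc4)(c4ccccc4)C(C)(C)C | intermediate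
22 | 3-[(S)-1-Ar-3-(trityloxy)propoxy]-2-[(Z)-4-(tert-butyldiphenylsilyloxy)-3-methylbut-2-enyl]cyclobut-2-enone | O=C1CC(O[C@H](c2ccc(O[Si](C(C)C)(C(C)C)C(C)C)c(O[Si](C(C)C)(C(C)C)C(C)C)c2)CCOC(c3ccccc3)(c3ccccc3)c3ccccc3)=C1C/C=C(/C)CO[Si](c4ccccc4)(c4ccccc4)C(C)(C)C | intermediate
23 | chloroacetaldehyde dimethyl acetal | COC(CCl)OC | starting material
24 | sodium methoxyacetylide | [Na+].[C-]#COC | intermediate
25 | methoxyacetylene | COC#C | intermediate
26 | vinylketene: 3-alkoxy-2-(allyl chain)buta-1,3-dien-1-one | O=C=C(C/C=C(/C)CO[Si](c4ccccc4)(c4ccccc4)C(C)(C)C)C(=C)O[C@H](c2ccc(O[Si](C(C)C)(C(C)C)C(C)C)c(O[Si](C(C)C)(C(C)C)C(C)C)c2)CCOC(c3ccccc3)(c3ccccc3)c3ccccc3 | intermediate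
27 | 4-(1-alkoxyvinyl)-3-methoxy-4-(allyl chain)cyclobut-2-enone, both epimers at C4 | O=C1C=C(OC)C1(C/C=C(/C)CO[Si](c4ccccc4)(c4ccccc4)C(C)(C)C)C(=C)O[C@H](c2ccc(O[Si](C(C)C)(C(C)C)C(C)C)c(O[Si](C(C)C)(C(C)C)C(C)C)c2)CCOC(c3ccccc3)(c3ccccc3)c3ccccc3 | intermediate
28 | dienylketene: 5-alkoxy-3-methoxy-4-(allyl chain)hexa-1,3,5-trien-1-one, ketenyl and alkoxyvinyl groups cis | O=C=C/C(OC)=C(/C/C=C(/C)CO[Si](c4ccccc4)(c4ccccc4)C(C)(C)C)C(=C)O[C@H](c2ccc(O[Si](C(C)C)(C(C)C)C(C)C)c(O[Si](C(C)C)(C(C)C)C(C)C)c2)CCOC(c3ccccc3)(c3ccccc3)c3ccccc3 | intermediate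
29 | 5-alkoxy-3-methoxy-4-(allyl chain)cyclohexa-2,4-dien-1-one | O=C1C=C(OC)C(C/C=C(/C)CO[Si](c4ccccc4)(c4ccccc4)C(C)(C)C)=C(O[C@H](c2ccc(O[Si](C(C)C)(C(C)C)C(C)C)c(O[Si](C(C)C)(C(C)C)C(C)C)c2)CCOC(c3ccccc3)(c3ccccc3)c3ccccc3)C1 | intermediate
30 | 3-methoxy-5-[(S)-1-Ar-3-(trityloxy)propoxy]-4-[(Z)-4-(tert-butyldiphenylsilyloxy)-3-methylbut-2-enyl]phenol | COc1cc(O)cc(O[C@H](c2ccc(O[Si](C(C)C)(C(C)C)C(C)C)c(O[Si](C(C)C)(C(C)C)C(C)C)c2)CCOC(c3ccccc3)(c3ccccc3)c3ccccc3)c1C/C=C(/C)CO[Si](c4ccccc4)(c4ccccc4)C(C)(C)C | intermediate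
31 | TBS ether of phenol 30 | COc1cc(O[Si](C)(C)C(C)(C)C)cc(O[C@H](c2ccc(O[Si](C(C)C)(C(C)C)C(C)C)c(O[Si](C(C)C)(C(C)C)C(C)C)c2)CCOC(c3ccccc3)(c3ccccc3)c3ccccc3)c1C/C=C(/C)CO[Si](c4ccccc4)(c4ccccc4)C(C)(C)C | intermediate
32 | (S)-3-Ar-3-(aryloxy)propan-1-ol (31 without trityl) | COc1cc(O[Si](C)(C)C(C)(C)C)cc(O[C@H](c2ccc(O[Si](C(C)C)(C(C)C)C(C)C)c(O[Si](C(C)C)(C(C)C)C(C)C)c2)CCO)c1C/C=C(/C)CO[Si](c4ccccc4)(c4ccccc4)C(C)(C)C | intermediate
33 | (S)-3-Ar-3-(aryloxy)propanal | COc1cc(O[Si](C)(C)C(C)(C)C)cc(O[C@H](c2ccc(O[Si](C(C)C)(C(C)C)C(C)C)c(O[Si](C(C)C)(C(C)C)C(C)C)c2)CC=O)c1C/C=C(/C)CO[Si](c4ccccc4)(c4ccccc4)C(C)(C)C | intermediate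
34 | (S)-3-Ar-3-(aryloxy)propanoic acid | COc1cc(O[Si](C)(C)C(C)(C)C)cc(O[C@H](c2ccc(O[Si](C(C)C)(C(C)C)C(C)C)c(O[Si](C(C)C)(C(C)C)C(C)C)c2)CC(=O)O)c1C/C=C(/C)CO[Si](c4ccccc4)(c4ccccc4)C(C)(C)C | intermediate
35 | mixed anhydride of 34 with trifluoroacetic acid | COc1cc(O[Si](C)(C)C(C)(C)C)cc(O[C@H](c2ccc(O[Si](C(C)C)(C(C)C)C(C)C)c(O[Si](C(C)C)(C(C)C)C(C)C)c2)CC(=O)OC(=O)C(F)(F)F)c1C/C=C(/C)CO[Si](c4ccccc4)(c4ccccc4)C(C)(C)C | intermediate
36 | (2S)-2-Ar-5-(tert-butyldimethylsilyloxy)-8-[(Z)-4-(tert-butyldiphenylsilyloxy)-3-methylbut-2-enyl]-7-methoxychroman-4-one | COc1cc(O[Si](C)(C)C(C)(C)C)c2c(c1C/C=C(/C)CO[Si](c4ccccc4)(c4ccccc4)C(C)(C)C)O[C@H](c3ccc(O[Si](C(C)C)(C(C)C)C(C)C)c(O[Si](C(C)C)(C(C)C)C(C)C)c3)CC2=O | intermediate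
37 | (2S)-2-(3,4-dihydroxyphenyl)-5-hydroxy-8-[(Z)-4-hydroxy-3-methylbut-2-enyl]-7-methoxychroman-4-one | COc1cc(O)c2c(c1C/C=C(/C)CO)O[C@H](c1ccc(O)c(O)c1)CC2=O | target

**Step count**

Total: 21 steps. Longest linear sequence: 15 steps (steps 1–6, 12–14, 16–21).

**Steps most likely to fail**

1. Step 16. The 4π opening of the donor-substituted cyclobutenone may be slower than thermal loss of the secondary benzylic alkoxy group or oligomerisation of methoxyacetylene and the ketene intermediates, so material could be consumed before the [2+2] step. Fallback by known chemistry, setting out from keto ester 3 and bromide 17 and returning at 31: hydrogenation of 3 with the (S)-BINAP catalyst should give ethyl (R)-3-Ar-3-hydroxypropanoate F1, LiBH4 reduction the (R)-diol F2, and tritylation the (R)-alcohol F3. Separately, commercial 5-methoxyresorcinol (COc1cc(O)cc(O)c1) would be C-alkylated with 17 (aq. KOH, 0 °C) to give, after separation from the 2-alkyl isomer, 4-alkyl-5-methoxyresorcinol F4. Its less hindered hydroxyl, para to the chain, would be silylated (TBSCl, imidazole) to phenol F5. Mitsunobu etherification of F5 with F3 (PPh3, DIAD, toluene, 0 °C) inverts the carbinol centre and gives 31.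

2. Step 12. Alkylation of the weakly nucleophilic lithium alkynyl ether may be slow, leaving time for base-mediated isomerisation of the skipped enyne and for rearrangement of the benzylic alkynyl ether on warming. Fallback, setting out from 9 and returning at 20: n-BuLi (2.1 equiv, THF, −78 to −40 °C) followed by a methanol quench at −78 °C should give the terminal (S)-1-Ar-3-(trityloxy)propyl ethynyl ether F6, which is coupled with 17 by copper catalysis under weak base (CuI cat., K2CO3, NaI, DMF, 0 °C to rt) to give 20 without a stoichiometric organolithium in the presence of the product.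

3. Step 20. The acid released during acylation may ionise the C2–O1 benzylic ether (cation stabilised by the para-silyloxy aryl group), with racemisation or loss of the aryloxy group, and the anhydride may trifluoroacetylate C6. Fallback, setting out from alcohol 32 and returning at 36: Dess–Martin oxidation (NaHCO3, CH2Cl2) stopped at aldehyde 33, which is isolated; intramolecular Friedel–Crafts hydroxyalkylation at C4a with a mild Lewis acid (MgBr2·OEt2, CH2Cl2, −40 °C) to the (2S)-flavan-4-ol F7 (both C4 epimers); and oxidation of the benzylic alcohol (Dess–Martin periodinane or MnO2) to 36.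

**Further compounds**

F1 | step 16 | ethyl (R)-3-[3,4-bis(triisopropylsilyloxy)phenyl]-3-hydroxypropanoate | O[C@@H](c2ccc(O[Si](C(C)C)(C(C)C)C(C)C)c(O[Si](C(C)C)(C(C)C)C(C)C)c2)CC(=O)OCC
F2 | step 16 | (R)-1-[3,4-bis(triisopropylsilyloxy)phenyl]propane-1,3-diol | O[C@@H](c2ccc(O[Si](C(C)C)(C(C)C)C(C)C)c(O[Si](C(C)C)(C(C)C)C(C)C)c2)CCO
F3 | step 16 | (R)-1-[3,4-bis(triisopropylsilyloxy)phenyl]-3-(trityloxy)propan-1-ol | O[C@@H](c2ccc(O[Si](C(C)C)(C(C)C)C(C)C)c(O[Si](C(C)C)(C(C)C)C(C)C)c2)CCOC(c3ccccc3)(c3ccccc3)c3ccccc3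
F4 | step 16 | 4-[(Z)-4-(tert-butyldiphenylsilyloxy)-3-methylbut-2-enyl]-5-methoxybenzene-1,3-diol | COc1cc(O)cc(O)c1C/C=C(/C)CO[Si](c4ccccc4)(c4ccccc4)C(C)(C)C
F5 | step 16 | 5-(tert-butyldimethylsilyloxy)-2-[(Z)-4-(tert-butyldiphenylsilyloxy)-3-methylbut-2-enyl]-3-methoxyphenol | COc1cc(O[Si](C)(C)C(C)(C)C)cc(O)c1C/C=C(/C)CO[Si](c4ccccc4)(c4ccccc4)C(C)(C)C
F6 | step 12 | (S)-1-[3,4-bis(triisopropylsilyloxy)phenyl]-3-(trityloxy)propyl ethynyl ether | C#CO[C@H](c2ccc(O[Si](C(C)C)(C(C)C)C(C)C)c(O[Si](C(C)C)(C(C)C)C(C)C)c2)CCOC(c3ccccc3)(c3ccccc3)c3ccccc3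
F7 | step 20 | (2S)-2-Ar-5-(tert-butyldimethylsilyloxy)-8-[(Z)-4-(tert-butyldiphenylsilyloxy)-3-methylbut-2-enyl]-7-methoxychroman-4-ol, both C4 epimers | COc1cc(O[Si](C)(C)C(C)(C)C)c2c(c1C/C=C(/C)CO[Si](c4ccccc4)(c4ccccc4)C(C)(C)C)O[C@H](c3ccc(O[Si](C(C)C)(C(C)C)C(C)C)c(O[Si](C(C)C)(C(C)C)C(C)C)c3)CC2O
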